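## Retrosynthetic overview
1. The 14-membered carbocycle is closed last, at the C4–C5 sp2–sp3 bond. A C5=C6 vinyl group is hydroborated and coupled intramolecularly (B-alkyl Suzuki) onto a (Z)-α-bromodienoate. This replaces the usual HWE, Stille or RCM closure.
2. The ε-lactone is made first, by alkyl–O rather than acyl–O bond formation. A tert-butyl (Z)-enoate opens a (7R,8R)-vinyl epoxide at tertiary C8 (7-exo, inversion). One step gives C8 (S) and free C7–OH (R).
3. Both stereocentres therefore come from a single Sharpless epoxidation of geraniol, which supplies C6–C11 and C19.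
4. C11=C12 comes from an Ando Z-olefination (East aldehyde + West phosphonate). C1=C2 comes from Red-Al/I2 followed by Negishi coupling. C3=C4 comes from a bromo-ylide Wittig.
5. Ring order: oxepinone (step 12), then macrocycle (step 16).

Assumption: locants are cembrane numbering (C1 bears iPr, C4 bears CO2Me, C7 bears OAc, C8 bears Me and O, C12 bears the lactone C=O, which is C20). The C11=C12 alkene has no descriptor in the SMILES and is taken as the ring-enforced Z geometry. The target is (7R,8S,1E,3E).

## Route

**Step 1**
Reactants: 1 geraniol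
Product: 2 (2R,3R)-2,3-epoxygeraniol
Conditions: Ti(OiPr)4 (10 mol %), D-(−)-DIPT (12 mol %), TBHP, 4 Å MS, CH2Cl2, −20 °C
Reagents that add atoms: tert-butyl hydroperoxide, CC(C)(C)OO
Why: In the Katsuki–Sharpless asymmetric epoxidation only the allylic-alcohol alkene reacts, and the D-(−)-tartrate catalyst gives the (2R,3R)-epoxide (about 95% ee, mirror image of the known L-tartrate result), setting C7 in its final configuration and C8 in the configuration to be inverted in step 12.

**Step 2**
Reactants: 2
Product: 3 (2S,3R)-3-methyl-3-(4-methylpent-3-enyl)oxirane-2-carbaldehyde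
Conditions: SO3·py, DMSO, Et3N, CH2Cl2, 0 °C
Reagents that add atoms: none
Why: The Parikh–Doering oxidation is non-acidic and leaves the epoxide and alkene untouched; the C2 descriptor changes to S only because CHO outranks C3, with no change in geometry.

**Step 3**
Reactants: 3; 4 methyltriphenylphosphonium bromide
Product: 5 (2R,3R)-3-ethenyl-2-methyl-2-(4-methylpent-3-enyl)oxirane
Conditions: 4, NaHMDS, THF, −78 → 0 °C
Reagents that add atoms: methyltriphenylphosphonium bromide, C[P+](c1ccccc1)(c1ccccc1)c1ccccc1.[Br-]
Why: Wittig methylenation of a Sharpless-derived epoxy aldehyde is the standard entry to vinyl epoxides, adds C5, and does not touch the non-enolisable epoxide stereocentres.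

**Step 4**
Reactants: 5
Product: 6 3-[(2R,3R)-3-ethenyl-2-methyloxiran-2-yl]propanal
Conditions: O3 (about 1 equiv, Sudan Red 7B end-point), pyridine, CH2Cl2, −78 °C; Me2S
Reagents that add atoms: ozone, [O-][O+]=O
Why: This is a chemoselective ozonolysis in which the electron-rich trisubstituted alkene reacts far faster than the monosubstituted vinyl group deactivated by its allylic C–O bond, the same selectivity seen with linalool.

**Step 5**
Reactants: 7 3-methylbut-1-yne; 8 paraformaldehyde
Product: 9 4-methylpent-2-yn-1-ol
Conditions: n-BuLi, THF, −78 °C; (CH2O)n, → rt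
Reagents that add atoms: paraformaldehyde, C=O
Why: Hydroxymethylation of a lithium acetylide is a routine 1,2-addition and installs C3.

**Step 6**
Reactants: 9
Product: 10 (2Z)-3-iodo-4-methylpent-2-en-1-ol
Conditions: Red-Al, THF, 0 °C → rt; EtOAc; I2, −78 → 0 °C
Reagents that add atoms: iodine, II
Why: Hydroxyl-directed trans-hydroalumination places Al on the distal carbon in a five-membered alkoxyaluminate, and iodinolysis with retention puts iodine (the future C14 position) cis to CH2OH (C3).

**Step 7**
Reactants: 10
Product: 11 tert-butyl{[(2Z)-3-iodo-4-methylpent-2-enyl]oxy}diphenylsilane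
Conditions: TBDPSCl, imidazole, CH2Cl2, rt
Reagents that add atoms: TBDPSCl, CC(C)(C)[Si](Cl)(c1ccccc1)c1ccccc1
Why: Standard silylation; TBDPS is chosen because it survives LDA, NaH and the BF3 step.

**Step 8**
Reactants: 11; 12 tert-butyl 4-bromobutanoate
Product: 13 tert-butyl (5E)-7-(tert-butyldiphenylsilyloxy)-5-isopropylhept-5-enoate
Conditions: 12, Zn dust, LiCl, THF, 40 °C; then 11, Pd(dppf)Cl2 (5 mol %), THF, 50 °C
Reagents that add atoms: tert-butyl 4-bromobutanoate, CC(C)(C)OC(=O)CCCBr
Why: Negishi sp2–sp3 coupling of an ester-tolerant alkylzinc proceeds with retention at the alkenyl iodide, so C14 ends up cis to C3 (the 1E geometry) and C12–C14 plus C20 arrive in one step.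

**Step 9**
Reactants: 13; 14 diphenyl chlorophosphite
Product: 15 tert-butyl (5E)-7-(tert-butyldiphenylsilyloxy)-2-(diphenoxyphosphoryl)-5-isopropylhept-5-enoate (racemic at C2; this centre is destroyed in step 11)
Conditions: LDA, THF, −78 °C; ClP(OPh)2, −78 °C → rt; 30% H2O2, 0 °C
Reagents that add atoms: diphenyl chlorophosphite, ClP(Oc1ccccc1)Oc1ccccc1; hydrogen peroxide, OO
Why: C-phosphinylation of an ester enolate with a P(III) chloride followed by P(III)→P(V) oxidation avoids the O-phosphorylation and proton-transfer quenching seen with P(V) chlorides.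

**Step 10**
Reactants: 16 methyl (triphenylphosphoranylidene)acetate
Product: 17 methyl bromo(triphenylphosphoranylidene)acetate
Conditions: Br2, CH2Cl2, 0 °C; aq K2CO3
Reagents that add atoms: bromine, BrBr
Why: Electrophilic bromination of a stabilised ylide followed by deprotonation of the phosphonium salt is the classical preparation of α-bromo ylides.

**Step 11**
Reactants: 15; 6
Product: 18 tert-butyl (2Z)-2-[(3E)-5-(tert-butyldiphenylsilyloxy)-3-isopropylpent-3-enyl]-5-[(2R,3R)-3-ethenyl-2-methyloxiran-2-yl]pent-2-enoate
Conditions: NaH, THF, 0 °C; then 6, −78 → 0 °C; chromatographic removal of the minor E isomer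
Reagents that add atoms: none (all atoms come from 6 and 15)
Why: In the Ando-type Z-selective Horner–Wadsworth–Emmons reaction the electron-poor diaryl phosphonate collapses irreversibly from the kinetic adduct, placing the ester (C20) cis to C10; the epoxide and vinyl group are inert to the stabilised anion.

**Step 12 (key step)**
Reactants: 18
Product: 19 (7S)-7-[(1R)-1-hydroxyprop-2-enyl]-7-methyl-3-[(3E)-5-(tert-butyldiphenylsilyloxy)-3-isopropylpent-3-enyl]-6,7-dihydrooxepin-2(5H)-one
Conditions: BF3·OEt2 (1.2 equiv), 2,6-di-tert-butylpyridine (0.5 equiv), CH2Cl2 (5 mM), −78 → −40 °C; aq NaHCO3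
Reagents that add atoms: none (isobutene is lost)
Why: Proposed new method: the BF3-activated epoxide is attacked from the backside at tertiary C8 by the carbonyl oxygen of the cis-held tert-butyl ester (7-exo-tet; C8 carries positive charge best, attack at C7 would need an 8-endo ring, and the β-oxygen discourages free ionisation), and the dialkoxycarbenium ion then loses isobutene, so C8 is inverted (R→S) while the C7–O bond is untouched (R); the closest known reaction types are Lewis-acid epoxide opening by tert-butyl esters or carbonates (5- and 6-exo) and tertiary-selective carboxylate opening of trisubstituted 2,3-epoxy alcohols.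

**Step 13**
Reactants: 19
Product: 20 (1R)-1-{(2S)-2-methyl-7-oxo-6-[(3E)-5-(tert-butyldiphenylsilyloxy)-3-isopropylpent-3-enyl]-2,3,4,7-tetrahydrooxepin-2-yl}prop-2-enyl acetate
Conditions: Ac2O, DMAP, pyridine, CH2Cl2, rt
Reagents that add atoms: acetic anhydride, CC(=O)OC(C)=O
Why: DMAP-catalysed acetylation of the only free hydroxyl proceeds with retention at C7.

**Step 14**
Reactants: 20
Product: 21 the corresponding primary allylic alcohol (C3–OH)
Conditions: TBAF/AcOH (1:1), THF, 0 °C → rt
Reagents that add atoms: none
Why: Buffered fluoride desilylation leaves the acetate and the hindered tertiary-alkyl lactone intact.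

**Step 15**
Reactants: 21; 17
Product: 22 methyl (2Z,4E)-2-bromo-5-isopropyl-7-{(7S)-7-[(1R)-1-acetoxyprop-2-enyl]-7-methyl-2-oxo-2,5,6,7-tetrahydrooxepin-3-yl}hepta-2,4-dienoate
Conditions: activated MnO2 (15 equiv), 17 (1.5 equiv), CH2Cl2, 40 °C
Reagents that add atoms: methyl bromo(triphenylphosphoranylidene)acetate, COC(=O)C(Br)=P(c1ccccc1)(c1ccccc1)c1ccccc1
Why: In this tandem oxidation–Wittig reaction the isomerisation-prone enal is trapped as it forms, and the stabilised bromo ylide places CO2Me trans to C2 (the Z-bromide), which pre-sets the 3E geometry.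

**Step 16 (macrocyclisation)**
Reactants: 22
Product: 23 Sarcrassin D
Conditions: 9-BBN-H (1.3 equiv), THF, 0 °C → rt; then syringe-pump addition into Pd(dppf)Cl2 (20 mol %), AsPh3 (40 mol %), Cs2CO3 (3 equiv), DMF–THF–H2O, 1 mM, 45 °C
Reagents that add atoms: none (9-BBN delivers only H; Br and B are lost)
Why: In this intramolecular B-alkyl Suzuki–Miyaura coupling 9-BBN adds only to the terminal vinyl group (boron at C5, which also removes the Pd-labile allylic acetate), and coupling at the α-bromoenoate is stereoretentive, so C5 ends up cis to C2 and no stereocentre is touched.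

## Compound list
| No. | Name | SMILES | Role |
|---|---|---|---|
| 1 | geraniol | CC(C)=CCC/C(C)=C/CO | starting material |
| 2 | (2R,3R)-2,3-epoxygeraniol | CC(C)=CCC[C@@]1(C)O[C@@H]1CO | intermediate |
| 3 | (2S,3R)-epoxygeranial | CC(C)=CCC[C@@]1(C)O[C@@H]1C=O | intermediate |
| 4 | methyltriphenylphosphonium bromide | C[P+](c1ccccc1)(c1ccccc1)c1ccccc1.[Br-] | starting material |
| 5 | (2R,3R)-3-ethenyl-2-methyl-2-(4-methylpent-3-enyl)oxirane | CC(C)=CCC[C@@]1(C)O[C@@H]1C=C | intermediate |
| 6 | 3-[(2R,3R)-3-ethenyl-2-methyloxiran-2-yl]propanal | O=CCC[C@@]1(C)O[C@@H]1C=C | intermediate |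
| 7 | 3-methylbut-1-yne | CC(C)C#C | starting material |
| 8 | paraformaldehyde | C=O | starting material |
| 9 | 4-methylpent-2-yn-1-ol | CC(C)C#CCO | intermediate |
| 10 | (2Z)-3-iodo-4-methylpent-2-en-1-ol | CC(C)/C(I)=C/CO | intermediate |
| 11 | TBDPS ether of 10 | CC(C)/C(I)=C/CO[Si](c1ccccc1)(c1ccccc1)C(C)(C)C | intermediate |
| 12 | tert-butyl 4-bromobutanoate | CC(C)(C)OC(=O)CCCBr | starting material |
| 13 | tert-butyl (5E)-7-(TBDPSO)-5-isopropylhept-5-enoate | CC(C)(C)OC(=O)CCC/C(C(C)C)=C\CO[Si](c1ccccc1)(c1ccccc1)C(C)(C)C | intermediate |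
| 14 | diphenyl chlorophosphite | ClP(Oc1ccccc1)Oc1ccccc1 | starting material |
| 15 | α-(diphenoxyphosphoryl) ester (West phosphonate) | CC(C)(C)OC(=O)C(CC/C(C(C)C)=C\CO[Si](c1ccccc1)(c1ccccc1)C(C)(C)C)P(=O)(Oc1ccccc1)Oc1ccccc1 | intermediate |
| 16 | methyl (triphenylphosphoranylidene)acetate | COC(=O)C=P(c1ccccc1)(c1ccccc1)c1ccccc1 | starting material |
| 17 | methyl bromo(triphenylphosphoranylidene)acetate | COC(=O)C(Br)=P(c1ccccc1)(c1ccccc1)c1ccccc1 | intermediate |
| 18 | (Z)-enoate vinyl epoxide | CC(C)(C)OC(=O)/C(CC/C(C(C)C)=C\CO[Si](c1ccccc1)(c1ccccc1)C(C)(C)C)=C\CC[C@@]1(C)O[C@@H]1C=C | intermediate |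
| 19 | (7S,1′R)-hydroxy oxepinone | CC(C)(C)[Si](c1ccccc1)(c1ccccc1)OC/C=C(/C(C)C)CCC1=CCC[C@](C)(OC1=O)[C@H](O)C=C | intermediate |
| 20 | C7 acetate of 19 | CC(C)(C)[Si](c1ccccc1)(c1ccccc1)OC/C=C(/C(C)C)CCC1=CCC[C@](C)(OC1=O)[C@H](OC(C)=O)C=C | intermediate |
| 21 | C3 allylic alcohol | OC/C=C(/C(C)C)CCC1=CCC[C@](C)(OC1=O)[C@H](OC(C)=O)C=C | intermediate |
| 22 | (2Z,4E)-α-bromodienoate | COC(=O)/C(Br)=C/C=C(/C(C)C)CCC1=CCC[C@](C)(OC1=O)[C@H](OC(C)=O)C=C | intermediate |
| 23 | Sarcrassin D | COC(=O)/C1=C/C=C(/C(C)C)CCC2=CCC[C@](C)(OC2=O)[C@H](OC(C)=O)CC1 | target |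

## Summary
Total steps: 16.
Longest linear sequence: 11 steps (steps 5–9, then 11–16, starting from 3-methylbut-1-yne). The geraniol branch is 10 steps.

Three steps most likely to fail:
1. **Step 12, the 7-exo epoxide-opening lactonisation.** Possible failures are a hydride shift to the vinyl ketone, opening at C7 or SN2′ opening, and partial SN1 scrambling at C8. Fallback: switch to acyl–O closure. Hydrolyse 18 with aqueous acid, so that water attacks C8 with the same inversion. Acetylate the secondary C7–OH, cleave the tert-butyl ester, and close the ring by mixed-anhydride (Shiina or Yamaguchi) lactonisation of the Z-acid onto the tertiary C8–OH.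
2. **Step 16, the macrocyclic B-alkyl Suzuki.** Possible failures are oligomerisation, protodeboronation and transannular strain. Fallback: move the ring closure to C3=C4. Hydroborate and oxidise the vinyl group of 20 to the C5 alcohol, convert it to the iodide, and alkylate trimethyl phosphonoacetate. Unmask and oxidise C3 to the enal, then cyclise by intramolecular Masamune–Roush HWE at high dilution.
3. **Step 11, Z-selectivity with a bulky α-chain and a tert-butyl ester.** Fallback: define the C11=C12 geometry by cross-coupling instead of olefination.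
   - Start from the aldehyde derived from O-silylated 2. It has no vinyl epoxide, so it is safe toward Pd(0).
   - Carry out Ramirez dibromo-olefination, then trans-selective Negishi coupling with the West homoallylic zinc reagent.
   - Carbonylate the remaining (Z)-bromide with Pd/CO to install C20.
   - Install the vinyl group afterwards by oxidation and methylenation.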